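The target is disconnected across ring C at C6a–C6b and C11a–O11. C11a is benzylic to ring A, whose oxygens on C1, C3 and C4a sit ortho, para and ortho to C11b. A 2H-chromene with a C6a=C11a double bond is therefore nucleophilic at C6a and leaves a well-stabilised cation at C11a. One titanium-promoted formal [3+2] addition to 2-methoxy-1,4-benzoquinone forms both bonds, closes ring C, brings in ring D with its C9 methoxy group, and sets C6a and C11a under a chiral diolate. The precursor is an achiral tricyclic chromene (rings A, B, E) carrying the C3 oxygen as an allyl ether.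

Key step: step 5

Remarks on the chemistry
- Numbering is that of the pterocarpan: ring A is C1–C4, C4a, C11b; ring B is O5, C6, C6a, C11a; ring C contains O11; ring D is C6b–C10a; ring E is the dimethyldihydropyran with its oxygen on C1 and its CH2 on C2.
- The C3 oxygen is carried as an allyl ether, not a benzyl ether. The C11a–O11 bond of a pterocarpan is itself a benzylic aryl ether, which hydrogenolysis over Pd/C would put at risk. The allyl group leaves under the palladium/formate conditions that remove the C8 oxygen.
- Assumption: the (R,R)-diol is written for step 5. The sense of induction with this chromene is to be fixed by a pilot run; the equally available (S,S)-diol takes its place if 11 forms as the mirror image.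

Step 1
Reactants: 1 2,4,6-trihydroxybenzaldehyde
Product: 2 4-(allyloxy)-2,6-dihydroxybenzaldehyde
Conditions: allyl bromide (1.0 equiv), KHCO3 (1.1 equiv), DMF, 25 → 40 °C
Reagents that add atoms: allyl bromide, C=CCBr
Why: Williamson etherification, in which the hydroxyl para to the formyl group is the most acidic and is not held in a hydrogen bond to the carbonyl, so one equivalent of weak base and of halide should alkylate it in preference to the two ortho hydroxyls.

Step 2
Reactants: 2 4-(allyloxy)-2,6-dihydroxybenzaldehyde; 3 1-bromo-3-methylbut-2-ene (prenyl bromide)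
Product: 4 4-(allyloxy)-2,6-dihydroxy-3-(3-methylbut-2-en-1-yl)benzaldehyde
Conditions: 3 (1.0 equiv), 10% aq. KOH, 0 °C → rt
Reagents that add atoms: none
Why: C-alkylation of an ambident phenoxide (prenylation of a phloroglucinol-type dianion in water, where hydrogen bonding masks the oxygens), in which C3 and C5 are equivalent by symmetry and each is activated by two ortho oxygens and one para oxygen, so only one mono-C-prenyl product can form.

Step 3
Reactants: 4 4-(allyloxy)-2,6-dihydroxy-3-(3-methylbut-2-en-1-yl)benzaldehyde
Product: 5 5-(allyloxy)-7-hydroxy-2,2-dimethylchromane-8-carbaldehyde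
Conditions: sulfonic acid resin (Amberlyst 15) or TsOH·H2O (cat.), toluene, 60 °C
Reagents that add atoms: none
Why: Acid-catalysed Markovnikov hydroalkoxylation (cycloisomerisation of an ortho-prenyl phenol to a 2,2-dimethylchroman), in which the tertiary cation can be captured only by the one free hydroxyl next to the prenyl group, because the other neighbour is the allyl ether, and this closes ring E.

Step 4
Reactants: 5 5-(allyloxy)-7-hydroxy-2,2-dimethylchromane-8-carbaldehyde; 6 vinyltriphenylphosphonium bromide
Product: 8 5-(allyloxy)-2,2-dimethyl-3,4-dihydro-2H,8H-pyrano[2,3-f]chromene (the 3-O-allyl chromene of rings A, B and E, alkene between C6a and C11a), via phosphorus ylide 7 (not isolated)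
Conditions: NaH (1.1 equiv), DMF, 0 °C; then 6 (1.2 equiv), 70 °C
Reagents that add atoms: none
Why: Schweizer reaction, in which the sodium phenoxide adds to the vinylphosphonium salt (oxa-Michael addition) to give ylide 7, whose intramolecular Wittig reaction with the neighbouring formyl group closes ring B and places the alkene between C6a and C11a.

Step 5
Reactants: 8 5-(allyloxy)-2,2-dimethyl-3,4-dihydro-2H,8H-pyrano[2,3-f]chromene; 9 2-methoxy-1,4-benzoquinone
Product: 11 (6aS,11aS)-3-(allyloxy)-8-hydroxy-9-methoxypterocarpan bearing ring E (the 3-O-allyl-8-hydroxy derivative of the target), via zwitterion 10 (not isolated)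
Conditions: TiCl4/Ti(OiPr)4 (1:1) premixed with (R,R)-TADDOL to give TiCl2(TADDOLate) (2.5 equiv), CH2Cl2, −78 °C; 9, then slow addition of 8; −78 → −40 °C; aq. NaHCO3
Reagents that add atoms: none
Why: Tetravalent titanium chelates the methoxy oxygen and the adjacent carbonyl of 9, which makes the unsubstituted ring carbon para to the methoxy-bearing carbon the electrophilic site; C6a of 8 adds there in a Michael-type step and gives zwitterion 10, a titanium dienolate with a C11a cation stabilised by the C1, C3 and C4a oxygens of ring A. The carbonyl oxygen next to the new C6a–C6b bond then captures C11a in a five-membered closure (5-exo-trig on the quinone-methide form C11a=C11b of the cation) that forms ring C, and loss of the C6b proton aromatises ring D to the C8 phenol. The closest known reaction type is the titanium-promoted formal [3+2] cycloaddition of 2-alkoxy-1,4-benzoquinones with styrenes and 2H-chromenes, including its TADDOLate version; the [2+2] mode that competes in such additions ionises at the same benzylic carbon on warming and converges on 11 without touching C6a. C6a is set by the chiral diolate, which blocks one face of the chelated quinone while the chromene stacks ring A over the quinone, so that only one alkene face can bond; C11a is set by the substrate, because ring C can only close cis onto ring B. The step needs regioselectivity in both partners and chemoselectivity for the chromene alkene: the first follows from chelation and from the benzylic polarisation of the styrene-type double bond, the second from the inertness of the unactivated allyl ether alkene towards the quinone complex at −78 °C.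

Step 6
Reactants: 11 (6aS,11aS)-3-(allyloxy)-8-hydroxy-9-methoxypterocarpan bearing ring E
Product: 12 the 8-trifluoromethanesulfonate of 11
Conditions: PhNTf2 (1.2 equiv), Et3N, DMAP (cat.), CH2Cl2, 0 °C → rt
Reagents that add atoms: N-phenylbis(trifluoromethanesulfonimide), O=S(=O)(N(c1ccccc1)S(=O)(=O)C(F)(F)F)C(F)(F)F
Why: Sulfonylation of the only free hydroxyl (C8) with N-phenyltriflimide under amine base, chosen over triflic anhydride so that no strong acid meets the acid-labile C11a–O11 bond.

Step 7
Reactants: 12 the 8-trifluoromethanesulfonate of 11
Product: 14 (6aS,11aS)-3-hydroxy-9-methoxypterocarpan bearing ring E (CNP0207547.1), via phenol triflate 13 (not isolated)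
Conditions: Pd(OAc)2 (10 mol %), 1,1'-bis(diphenylphosphino)ferrocene (12 mol %), HCO2H (5 equiv), Et3N (7 equiv), DMF, 25 °C, then 70 °C
Reagents that add atoms: none
Why: Two known palladium–formate reactions run in one flask: zerovalent palladium ionises the allyl aryl ether to a π-allyl complex that formate reduces to propene (Tsuji–Trost deallylation), and on warming it inserts into the aryl triflate, after which formate delivers hydride and reductive elimination leaves C8–H (reduction of an aryl triflate), neither reaction touching C6a, C11a or the C11a–O11 bond.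

Compound list
1 | 2,4,6-trihydroxybenzaldehyde | O=Cc1c(O)cc(O)cc1O | starting material
2 | 4-(allyloxy)-2,6-dihydroxybenzaldehyde | O=Cc1c(O)cc(OCC=C)cc1O | intermediate
3 | 1-bromo-3-methylbut-2-ene (prenyl bromide) | CC(C)=CCBr | starting material
4 | 4-(allyloxy)-2,6-dihydroxy-3-(3-methylbut-2-en-1-yl)benzaldehyde | O=Cc1c(O)cc(OCC=C)c(CC=C(C)C)c1O | intermediate
5 | 5-(allyloxy)-7-hydroxy-2,2-dimethylchromane-8-carbaldehyde (rings A and E) | CC1(C)CCc2c(OCC=C)cc(O)c(C=O)c2O1 | intermediate
6 | vinyltriphenylphosphonium bromide | C=C[P+](c1ccccc1)(c1ccccc1)c1ccccc1.[Br-] | starting material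
7 | phosphorus ylide from 5 and 6: [2-(aryloxy)ethylidene]triphenylphosphorane with the formyl group still in place (not isolated) | CC1(C)CCc2c(OCC=C)cc(OCC=P(c3ccccc3)(c3ccccc3)c3ccccc3)c(C=O)c2O1 | intermediate
8 | 5-(allyloxy)-2,2-dimethyl-3,4-dihydro-2H,8H-pyrano[2,3-f]chromene (3-O-allyl chromene of rings A, B, E; alkene C6a=C11a) | CC1(C)CCc2c(OCC=C)cc3OCC=Cc3c2O1 | intermediate
9 | 2-methoxy-1,4-benzoquinone | COC1=CC(=O)C=CC1=O | starting material
10 | zwitterion after C6a–C6b bond formation: C11a benzylic cation and dienolate, drawn without titanium, C6a already configured (not isolated) | CC1(C)CCc2c(OCC=C)cc3OC[C@@H]([CH+]c3c2O1)C1C=C([O-])C(OC)=CC1=O | intermediate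
11 | (6aS,11aS)-3-(allyloxy)-8-hydroxy-9-methoxypterocarpan with ring E (O on C1, CH2 on C2, gem-dimethyl next to O), cis-fused | COc1c(O)cc2c(c1)O[C@@H]1c3c(cc(OCC=C)c4c3OC(C)(C)CC4)OC[C@H]21 | intermediate
12 | (6aS,11aS)-3-(allyloxy)-9-methoxy-8-(trifluoromethanesulfonyloxy)pterocarpan with ring E | COc1c(OS(=O)(=O)C(F)(F)F)cc2c(c1)O[C@@H]1c3c(cc(OCC=C)c4c3OC(C)(C)CC4)OC[C@H]21 | intermediate
13 | (6aS,11aS)-3-hydroxy-9-methoxy-8-(trifluoromethanesulfonyloxy)pterocarpan with ring E (not isolated) | COc1c(OS(=O)(=O)C(F)(F)F)cc2c(c1)O[C@@H]1c3c(cc(O)c4c3OC(C)(C)CC4)OC[C@H]21 | intermediate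
14 | (6aS,11aS)-3-hydroxy-9-methoxypterocarpan with ring E, CNP0207547.1 | COc1ccc2c(c1)O[C@@H]1c3c(cc(O)c4c3OC(C)(C)CC4)OC[C@H]21 | target

Total step count: 7. Longest linear sequence: 7 steps, from 1 to 14; 3, 6 and 9 enter as purchased materials.

Steps most likely to fail

Step 5. The facial selectivity at C6a may be poor: the diolate differentiates the quinone faces, but the chromene must also hold one stacked orientation for this to translate into one alkene face. Diversion into the [2+2] mode, or Friedel–Crafts attack by the electron-rich ring A, may accompany this. The fallback sets out from 8 and 9 and comes back at 11. The addition is run with the achiral promoter TiCl2(OiPr)2 (TiCl4 plus Ti(OiPr)4, CH2Cl2, −78 °C), which should give the racemic cis-fused phenol F1. F1 is then resolved by preparative chromatography on a chiral stationary phase (cellulose tris(3,5-dimethylphenylcarbamate), hexane/propan-2-ol), and the (6aS,11aS) enantiomer is 11.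

Step 2. O-Alkylation and double alkylation may outrun mono-C-prenylation. The fallback sets out from 2 and comes back at 4. One of the two equivalent hydroxyls is etherified with 3-chloro-3-methylbut-1-yne (K2CO3, KI, CuI cat., acetone, 55 °C) to give 4-(allyloxy)-2-hydroxy-6-[(2-methylbut-3-yn-2-yl)oxy]benzaldehyde F2; the remaining hydroxyl stays chelated to the carbonyl. Semihydrogenation of the alkyne (H2, Pd/CaCO3 poisoned with Pb(OAc)2, quinoline, EtOAc, rt) gives the 1,1-dimethylallyl ether 4-(allyloxy)-2-hydroxy-6-[(2-methylbut-3-en-2-yl)oxy]benzaldehyde F3. Aromatic Claisen rearrangement (toluene, 110 °C) then delivers the group with allylic inversion, as a prenyl group, to the only free ortho carbon; this is 4. The simple allyl ether should not rearrange at this temperature.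

Step 4. The intramolecular Wittig closure may be slow on an aldehyde flanked by two oxygens, and the electron-rich chromene may oligomerise under heat or traces of acid during isolation. The fallback sets out from 5 and comes back at 8. The phenol is allylated (allyl bromide, K2CO3, DMF, rt) to give 5,7-bis(allyloxy)-2,2-dimethylchromane-8-carbaldehyde F4. Wittig methylenation (Ph3P=CH2 from Ph3PCH3Br and KOtBu, THF, 0 °C) gives 5,7-bis(allyloxy)-2,2-dimethyl-8-vinylchromane F5. Ring-closing metathesis between the vinyl group and the ortho allyloxy group (second-generation Grubbs catalyst RuCl2(=CHPh)(H2IMes)(PCy3), CH2Cl2, 0.01 M, 40 °C) closes ring B with loss of ethene. The other allyl ether is para to the vinyl group, cannot ring-close, and remains as the C3 protecting group.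

Further compounds
F1 | step 5 | racemic cis-fused 3-(allyloxy)-8-hydroxy-9-methoxypterocarpan with ring E (both enantiomers, relative configuration 6aS*,11aS*) | COc1c(O)cc2c(c1)OC1c3c(cc(OCC=C)c4c3OC(C)(C)CC4)OCC21
F2 | step 2 | 4-(allyloxy)-2-hydroxy-6-[(2-methylbut-3-yn-2-yl)oxy]benzaldehyde | O=Cc1c(O)cc(OCC=C)cc1OC(C)(C)C#C
F3 | step 2 | 4-(allyloxy)-2-hydroxy-6-[(2-methylbut-3-en-2-yl)oxy]benzaldehyde | O=Cc1c(O)cc(OCC=C)cc1OC(C)(C)C=C
F4 | step 4 | 5,7-bis(allyloxy)-2,2-dimethylchromane-8-carbaldehyde | CC1(C)CCc2c(OCC=C)cc(OCC=C)c(C=O)c2O1
F5 | step 4 | 5,7-bis(allyloxy)-2,2-dimethyl-8-vinylchromane | CC1(C)CCc2c(OCC=C)cc(OCC=C)c(C=C)c2O1
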